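Draw Thursday's flask as one curve before asking what any option does to it.

common to all: starting material 23 mM; partner 21.8 mM
- Thursday's: temperature 5 °C; the very flask that is asked about, followed so far
- Monday's: temperature −10 °C; run made earlier
- flask: temperature 5 °C; time 30 min

- Thursday's (time / min: single product / %): 4.00: 20.2; 8.00: 19.9; 12.0: 18.1; 15.0: 16.5; 20.0: 14.4; 25.0: 12.7; 30.0: 11.4
- Monday's (time / min: single product / %): 8.00: 21.7; 15.0: 25.2; 25.0: 25.5; 30.0: 25.9; 40.0: 23.9; 50.0: 22.7; 60.0: 21.6

(scatter of a reading: 0.3 percentage points)

- birch: at 30 min raise the temperature by 25 K, then wait 30 min
- alder: at 30 min take out 90% of the single product then present, then wait 30 min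
- elm: change nothing and wait 30 min more
- oak: at 30 min add partner, 100% of the amount charged, then wait 30 min

- single product that was removed still counts
- what was read earlier has a scatter of 0.3 percentage points, one standard deviation
- additions bring no volume worth counting

- single product, in percent of the starting material first charged, at 30 min
- the option that brings most further single product ("none" if no option brings more than 2 percentage points) (birch / alder / elm / oak / none)
- single product present, with what was taken out counted in, in percent of the starting material first charged, after birch
- single product present, with what was taken out counted in, in percent of the starting material first charged, after oak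

In Thursday's flask the single product climbed to 20.2% within 4.00 min, the highest reading of that run. It stood at 19.9% at 8.00 min, which I read as the knee, and then fell with a slope that eased. The drop from 15.0 min to 20.0 min was 2.1 percentage points, and the drop from 25.0 min to 30.0 min was 1.3 points.

I supposed that formation was over in this tail and that the rate of fall was proportional to the distance above a level, a relaxation. Integrated, that distance halves in a fixed time, which these two drops put at 14.5 min. The distance still open at 30.0 min then came out at 4.8 points, so I extrapolated a level near 6.60%. Carried back to time zero, the same curve gives 26.8%, which I called the pool: my estimate of the single product made in Thursday's flask, counted as if none had yet moved into some unread form. That extrapolated level is about a quarter of the pool. With a scatter of 0.3 points on each reading, these are rough readings.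

So I reckoned elm as a loss of 3.7 points. For alder, the pool less what was removed came to 16.6%, and a quarter of that, approached over 30 min, gave a gain of 2.2 points, more than the 2 points margin. Birch and oak I left open, having no level read at the higher temperature and no reading of partner.

The forecast gave 11.4% now, oak as best, 1% after birch and 16% after oak, holding that “the stall most likely means partner is spent”.

The flask gave 11.5% at 30 min, and the best option was birch, bringing 10 points to reach 21.6%, while alder brought 4.6 points and oak ended at 8.15%.

    starting material + partner → other mono adduct (k = 11.0 L mol⁻¹ min⁻¹, Ea = 41.0 kJ mol⁻¹)
    partner + other mono adduct → double product (k = 6.90 L mol⁻¹ min⁻¹, Ea = 45.0 kJ mol⁻¹)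
    single product ⇌ isomer of the product (K = 2.20, k = 0.0590 min⁻¹, Ea = 77.0 kJ mol⁻¹, ΔH = −49.0 kJ mol⁻¹)
    partner + single product → double product (k = 3.10 L mol⁻¹ min⁻¹, Ea = 60.0 kJ mol⁻¹)
    starting material + partner → single product (k = 8.30 L mol⁻¹ min⁻¹, Ea = 38.0 kJ mol⁻¹)
    (constants at 5 °C)

At 30 min the flask held 18.4% as isomer of the product, and the relaxation half-life of single product and isomer of the product by that step alone, both ways together, is 8.08 min, shorter than that time. Against my pool of 26.8%, the single product stood at 42.9% now and at 80.6% after birch. The repeat at −10 °C, with the same charges, held 25.4% of single product at 30 min, which is 94.8% of that pool, beside 5.87% of isomer of the product.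

(Readings and results were generated by integration on assumed constants; the scatter is artificial.)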